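**Retrosynthetic overview**
1. Target 22 ⇐ alcohol 21: the oxa-bridge is closed last by 5-exo oxa-Michael addition onto the ring A enone; the acrylic acid comes from methyl ketone 18 via enol triflate 19 and hydroxycarbonylation.
2. The spiro δ-lactone, the bond joining ring A to ring C and three stereocentres ⇐ one formal [4+2] annulation of methylene dienone 8 with acid 15 (new reaction).
3. Ring A (8) ⇐ enone 7 ⇐ organocatalytic asymmetric Michael addition of isobutyraldehyde to Knoevenagel acceptor 3, Robinson-type closure and decarboxylation (first stereocentre).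
4. Ring C (15) ⇐ ethyl acetoacetate + vinylphosphonate + acrolein (Michael, Michael/Horner–Wadsworth–Emmons), then hydrolysis–decarboxylation; its single ketone α-centre is labile and is fixed by equilibration after the annulation.
5. Ring order: ring A carbocycle → ring C carbocycle (separate branch) → spiro δ-lactone → oxa-bridge.

Assumption: the (1R,2R) amine–thiourea catalyst gives the (3S) Michael adduct 5; if a test run shows the opposite sense, its commercial (1S,2S) enantiomer is used with no other change.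

Step 1
Reactants: 1 tert-butyl 3-oxobutanoate; 2 {[tert-butyl(diphenyl)silyl]oxy}acetaldehyde
Product: 3 tert-butyl 2-acetyl-4-{[tert-butyl(diphenyl)silyl]oxy}but-2-enoate (E/Z mixture)
Conditions: piperidine (10 mol%), AcOH (10 mol%), 4 Å MS, CH2Cl2, 0 °C to rt
Reagents that add atoms: none
Why: Knoevenagel condensation of an active methylene compound with an unhindered aldehyde; no stereocentre is formed and both alkene isomers feed the same Michael addition.

Step 2
Reactants: 3 tert-butyl 2-acetyl-4-{[tert-butyl(diphenyl)silyl]oxy}but-2-enoate; 4 2-methylpropanal (3 equiv)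
Product: 7 (5S)-5-({[tert-butyl(diphenyl)silyl]oxy}methyl)-4,4-dimethylcyclohex-2-en-1-one, via Michael adduct 5 (not isolated), via keto ester 6 (not isolated)
Conditions: 1-[(1R,2R)-2-aminocyclohexyl]-3-[3,5-bis(trifluoromethyl)phenyl]thiourea (20 mol%), PhCO2H (20 mol%), toluene, rt; then TsOH·H2O (30 mol%), 80 °C
Reagents that add atoms: none
Why: Enamine-mediated asymmetric Michael addition of the α-branched aldehyde to the thiourea-bound alkylidene acetoacetate sets the first stereocentre (catalyst-controlled face), and the acid then drives a Robinson-type aldol condensation of the methyl ketone onto the neopentyl aldehyde, tert-butyl ester cleavage and decarboxylation of the β-keto acid.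

Step 3
Reactants: 7 (5S)-5-({[tert-butyl(diphenyl)silyl]oxy}methyl)-4,4-dimethylcyclohex-2-en-1-one
Product: 8 (5R)-5-({[tert-butyl(diphenyl)silyl]oxy}methyl)-4,4-dimethyl-6-methylidenecyclohex-2-en-1-one
Conditions: (CH2O)n, iPr2NH·CF3CO2H (1 equiv), CF3CO2H (10 mol%), THF, 65 °C; used at once
Reagents that add atoms: paraformaldehyde (as formaldehyde), C=O
Why: Mannich-type α-methylenation (iminium addition, then β-elimination of the amine) at C6, the only enolisable carbon of the enone; the stereocentre is untouched and its label changes from S to R only through CIP priorities.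

Step 4
Reactants: 9 ethyl 3-oxobutanoate; 10 ethyl 2-(diethoxyphosphoryl)prop-2-enoate
Product: 11 diethyl 2-acetyl-4-(diethoxyphosphoryl)pentanedioate (racemic diastereomer mixture)
Conditions: 10 added dropwise over 2 h to 9 and DBU (5 mol%), THF, 0 °C to rt
Reagents that add atoms: none
Why: Base-catalysed Michael addition of the β-keto ester to the vinylphosphonate, in which the slow addition of 10 keeps the keto ester in excess over the acceptor at all times so that a second addition to the more hindered adduct is suppressed; the stereocentres formed are racemic and are destroyed or equilibrated later.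

Step 5
Reactants: 11 diethyl 2-acetyl-4-(diethoxyphosphoryl)pentanedioate; 12 prop-2-enal
Product: 14 diethyl 1-acetylcyclohex-3-ene-1,3-dicarboxylate (racemic), via keto aldehyde 13 (not isolated)
Conditions: 12, DBU (5 mol%), THF, −20 °C; then Cs2CO3 (1.5 equiv), EtOH, 0 °C to rt
Reagents that add atoms: none
Why: Michael addition of the more acidic β-keto ester carbon to acrolein, then intramolecular Horner–Wadsworth–Emmons olefination of the phosphonate carbanion with the new aldehyde, which outruns aldol reaction of the methyl ketone and closes ring C with the enoate double bond in place.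

Step 6
Reactants: 14 diethyl 1-acetylcyclohex-3-ene-1,3-dicarboxylate
Product: 15 5-acetylcyclohex-1-ene-1-carboxylic acid (racemic)
Conditions: 6 M HCl, AcOH, 100 °C
Reagents that add atoms: water, O
Why: Acid hydrolysis of both esters and decarboxylation of the β-keto acid (ketonic cleavage of an acetoacetic ester); the remaining centre α to the acetyl group is configurationally labile and is fixed only in step 7.

Step 7
Reactants: 8 (5R)-5-({[tert-butyl(diphenyl)silyl]oxy}methyl)-4,4-dimethyl-6-methylidenecyclohex-2-en-1-one; 15 5-acetylcyclohex-1-ene-1-carboxylic acid (1.3 equiv)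
Product: 18 (1S,6R,4a'R,7'R,8a'S)-7'-acetyl-6-({[tert-butyl(diphenyl)silyl]oxy}methyl)-5,5-dimethyloctahydrospiro[cyclohex-3-ene-1,4'-isochromene]-1',2-dione, via ester 16 (not isolated), via epimer mixture 17 (not isolated)
Conditions: DBU (0.3 equiv), MeCN, 50 °C; then DBU (1.5 equiv), 50 °C
Reagents that add atoms: none
Why: Proposed new method: a base-mediated formal [4+2] annulation of an α-methylene ketone with an α,β-unsaturated carboxylic acid, in which the carboxylate of 15 adds reversibly to the exocyclic enone carbon of 8 (oxa-Michael), the β-acyloxy dienolate (also re-formed from its keto tautomer 16) closes by 6-endo-trig intramolecular Michael addition onto its own cyclohexenoate β-carbon and the ester enolate is protonated by 15 so that base is catalytic; the closest known reactions are oxa-Michael/Michael domino annulations and intramolecular Michael lactonisations of tethered enoates; the spiro carbon is set by attack anti to the pseudoaxial CH2OSi group at C6, C4a' by a chair-like transition state that turns ring C away from the C6/CMe2 flank, C8a' by protonation of the ester enolate trans to the new bond (cis-fused lactone), and C7' by the final DBU equilibration to the equatorial acetyl epimer (the axial one is syn-diaxial to the lactone carbonyl carbon), so both enantiomers of 15 converge on 18.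

Step 8
Reactants: 18 (1S,6R,4a'R,7'R,8a'S)-7'-acetyl-6-({[tert-butyl(diphenyl)silyl]oxy}methyl)-5,5-dimethyloctahydrospiro[cyclohex-3-ene-1,4'-isochromene]-1',2-dione
Product: 19 1-[(1S,6R,4a'R,7'R,8a'S)-6-({[tert-butyl(diphenyl)silyl]oxy}methyl)-5,5-dimethyl-1',2-dioxooctahydrospiro[cyclohex-3-ene-1,4'-isochromen]-7'-yl]ethenyl trifluoromethanesulfonate
Conditions: KN(SiMe3)2 (1.05 equiv), THF, −78 °C; then PhNTf2, −78 to 0 °C
Reagents that add atoms: N-phenylbis(trifluoromethanesulfonimide), O=S(=O)(N(c1ccccc1)S(=O)(=O)C(F)(F)F)C(F)(F)F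
Why: Kinetic deprotonation of the methyl ketone at CH3 and O-triflation of the enolate (enol triflate formation); the ring A enone has no enolisable hydrogen, the lactone α-hydrogen is less acidic, and no stereocentre is touched.

Step 9
Reactants: 19 1-[(1S,6R,4a'R,7'R,8a'S)-6-({[tert-butyl(diphenyl)silyl]oxy}methyl)-5,5-dimethyl-1',2-dioxooctahydrospiro[cyclohex-3-ene-1,4'-isochromen]-7'-yl]ethenyl trifluoromethanesulfonate
Product: 20 2-[(1S,6R,4a'R,7'R,8a'S)-6-({[tert-butyl(diphenyl)silyl]oxy}methyl)-5,5-dimethyl-1',2-dioxooctahydrospiro[cyclohex-3-ene-1,4'-isochromen]-7'-yl]prop-2-enoic acid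
Conditions: Pd(OAc)2 (5 mol%), PPh3 (10 mol%), CO (1 atm), KOAc (4 equiv), DMF/H2O, 50 °C; acidic work-up
Reagents that add atoms: carbon monoxide, [C-]#[O+]; water, O
Why: Palladium-catalysed hydroxycarbonylation of a vinyl triflate (oxidative addition to zerovalent palladium, CO insertion, hydrolysis of the acylpalladium) gives the α-substituted acrylic acid under conditions that leave the lactone, enone and silyl ether intact.

Step 10
Reactants: 20 2-[(1S,6R,4a'R,7'R,8a'S)-6-({[tert-butyl(diphenyl)silyl]oxy}methyl)-5,5-dimethyl-1',2-dioxooctahydrospiro[cyclohex-3-ene-1,4'-isochromen]-7'-yl]prop-2-enoic acid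
Product: 22 2-[(1R,2S,5R,4a'R,7'R,8a'S)-8,8-dimethyl-1',3-dioxooctahydrospiro[6-oxabicyclo[3.2.1]octane-2,4'-isochromen]-7'-yl]prop-2-enoic acid (CNP0268721.2), via alcohol 21 (not isolated)
Conditions: HF·pyridine, THF, 0 °C to rt; then DBU (1.5 equiv), CH2Cl2, 0 °C to rt; dilute HCl work-up
Reagents that add atoms: none
Why: Fluoride desilylation, then 5-exo-trig oxa-Michael addition of the primary alcohol to the enone β-carbon (helped by the gem-dimethyl group); the one-carbon tether can only bridge cis, so the new C–O stereocentre is fixed by the neighbouring CH stereocentre.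

**Compound list**
1 | tert-butyl 3-oxobutanoate | CC(=O)CC(=O)OC(C)(C)C | starting material
2 | {[tert-butyl(diphenyl)silyl]oxy}acetaldehyde | O=CCO[Si](c1ccccc1)(c1ccccc1)C(C)(C)C | starting material
3 | tert-butyl 2-acetyl-4-{[tert-butyl(diphenyl)silyl]oxy}but-2-enoate (E/Z mixture) | CC(=O)C(=CCO[Si](c1ccccc1)(c1ccccc1)C(C)(C)C)C(=O)OC(C)(C)C | intermediate
4 | 2-methylpropanal | CC(C)C=O | starting material
5 | tert-butyl (3S)-2-acetyl-3-({[tert-butyl(diphenyl)silyl]oxy}methyl)-4,4-dimethyl-5-oxopentanoate (both C2 epimers) | CC(C)(C)[Si](c1ccccc1)(c1ccccc1)OC[C@@H](C(C(C)=O)C(=O)OC(C)(C)C)C(C)(C)C=O | intermediate (not isolated)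
6 | tert-butyl (6S)-6-({[tert-butyl(diphenyl)silyl]oxy}methyl)-5,5-dimethyl-2-oxocyclohex-3-ene-1-carboxylate (both C1 epimers) | CC(C)(C)[Si](c1ccccc1)(c1ccccc1)OC[C@@H]1C(C)(C)C=CC(=O)C1C(=O)OC(C)(C)C | intermediate (not isolated)
7 | (5S)-5-({[tert-butyl(diphenyl)silyl]oxy}methyl)-4,4-dimethylcyclohex-2-en-1-one | CC(C)(C)[Si](c1ccccc1)(c1ccccc1)OC[C@@H]1C(C)(C)C=CC(=O)C1 | intermediate
8 | (5R)-5-({[tert-butyl(diphenyl)silyl]oxy}methyl)-4,4-dimethyl-6-methylidenecyclohex-2-en-1-one | CC(C)(C)[Si](c1ccccc1)(c1ccccc1)OC[C@@H]1C(C)(C)C=CC(=O)C1=C | intermediate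
9 | ethyl 3-oxobutanoate | CCOC(=O)CC(C)=O | starting material
10 | ethyl 2-(diethoxyphosphoryl)prop-2-enoate | C=C(C(=O)OCC)P(=O)(OCC)OCC | starting material
11 | diethyl 2-acetyl-4-(diethoxyphosphoryl)pentanedioate (racemic diastereomer mixture) | CCOC(=O)C(C(C)=O)CC(C(=O)OCC)P(=O)(OCC)OCC | intermediate
12 | prop-2-enal | C=CC=O | starting material
13 | diethyl 2-acetyl-4-(diethoxyphosphoryl)-2-(3-oxopropyl)pentanedioate (racemic diastereomer mixture) | CCOC(=O)C(CCC=O)(C(C)=O)CC(C(=O)OCC)P(=O)(OCC)OCC | intermediate (not isolated)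
14 | diethyl 1-acetylcyclohex-3-ene-1,3-dicarboxylate (racemic) | CCOC(=O)C1=CCCC(C1)(C(C)=O)C(=O)OCC | intermediate
15 | 5-acetylcyclohex-1-ene-1-carboxylic acid (racemic, labile centre) | CC(=O)C1CCC=C(C1)C(=O)O | intermediate
16 | [(1RS,6S)-6-({[tert-butyl(diphenyl)silyl]oxy}methyl)-5,5-dimethyl-2-oxocyclohex-3-en-1-yl]methyl (5RS)-5-acetylcyclohex-1-ene-1-carboxylate | CC(C)(C)[Si](c1ccccc1)(c1ccccc1)OC[C@@H]1C(C)(C)C=CC(=O)C1COC(=O)C1=CCCC(C1)C(C)=O | intermediate (not isolated)
17 | (1S,6R,4a'R,7'RS,8a'S)-7'-acetyl-6-({[tert-butyl(diphenyl)silyl]oxy}methyl)-5,5-dimethyloctahydrospiro[cyclohex-3-ene-1,4'-isochromene]-1',2-dione (C7' epimer mixture) | CC(=O)C1CC[C@@H]2[C@H](C1)C(=O)OC[C@]21C(=O)C=CC(C)(C)[C@H]1CO[Si](c1ccccc1)(c1ccccc1)C(C)(C)C | intermediate (not isolated)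
18 | (1S,6R,4a'R,7'R,8a'S)-7'-acetyl-6-({[tert-butyl(diphenyl)silyl]oxy}methyl)-5,5-dimethyloctahydrospiro[cyclohex-3-ene-1,4'-isochromene]-1',2-dione | CC(=O)[C@@H]1CC[C@@H]2[C@H](C1)C(=O)OC[C@]21C(=O)C=CC(C)(C)[C@H]1CO[Si](c1ccccc1)(c1ccccc1)C(C)(C)C | intermediate
19 | 1-[(1S,6R,4a'R,7'R,8a'S)-6-({[tert-butyl(diphenyl)silyl]oxy}methyl)-5,5-dimethyl-1',2-dioxooctahydrospiro[cyclohex-3-ene-1,4'-isochromen]-7'-yl]ethenyl trifluoromethanesulfonate | C=C(OS(=O)(=O)C(F)(F)F)[C@@H]1CC[C@@H]2[C@H](C1)C(=O)OC[C@]21C(=O)C=CC(C)(C)[C@H]1CO[Si](c1ccccc1)(c1ccccc1)C(C)(C)C | intermediate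
20 | 2-[(1S,6R,4a'R,7'R,8a'S)-6-({[tert-butyl(diphenyl)silyl]oxy}methyl)-5,5-dimethyl-1',2-dioxooctahydrospiro[cyclohex-3-ene-1,4'-isochromen]-7'-yl]prop-2-enoic acid | C=C(C(=O)O)[C@@H]1CC[C@@H]2[C@H](C1)C(=O)OC[C@]21C(=O)C=CC(C)(C)[C@H]1CO[Si](c1ccccc1)(c1ccccc1)C(C)(C)C | intermediate
21 | 2-[(1S,6R,4a'R,7'R,8a'S)-6-(hydroxymethyl)-5,5-dimethyl-1',2-dioxooctahydrospiro[cyclohex-3-ene-1,4'-isochromen]-7'-yl]prop-2-enoic acid | C=C(C(=O)O)[C@@H]1CC[C@@H]2[C@H](C1)C(=O)OC[C@]21C(=O)C=CC(C)(C)[C@H]1CO | intermediate (not isolated)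
22 | 2-[(1R,2S,5R,4a'R,7'R,8a'S)-8,8-dimethyl-1',3-dioxooctahydrospiro[6-oxabicyclo[3.2.1]octane-2,4'-isochromen]-7'-yl]prop-2-enoic acid (CNP0268721.2) | C=C(C(=O)O)[C@@H]1CC[C@@H]2[C@H](C1)C(=O)OC[C@]21C(=O)C[C@H]2OC[C@@H]1C2(C)C | target

**Step count**
Total steps: 10. Longest linear sequence: 7 (steps 1, 2, 3, 7, 8, 9, 10); steps 4–6 form the ring C branch.

**Steps most likely to fail**

Step 7 (the proposed annulation). The Michael closure onto a trisubstituted cyclohexenoate may be slower than retro-oxa-Michael, oligomerisation or exo-to-endo isomerisation of 8, and the facial selectivity at the spiro carbon rests on substrate control alone. The fallback uses known chemistry, sets out from 7 (with 15) and comes back at 18. The lithium dienolate of 7 (LiN(iPr)2, THF, −78 °C) is trapped with monomeric formaldehyde to give the hydroxymethyl ketone F1. Steglich esterification of F1 with 15 (EDC, DMAP, CH2Cl2) gives ester 16, now isolated. Soft enolisation (Me3SiOTf, Et3N) converts both ketones into the bis(silyl enol ether) F2. TiCl4 at −78 °C then closes the lactone by an intramolecular Mukaiyama–Michael addition that never passes through the free β-acyloxy enolate. Aqueous work-up gives 17 and the DBU equilibration of step 7 gives 18.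

Step 2 (asymmetric Michael addition and Robinson closure). The E/Z mixture of a hindered alkylidene acetoacetate may react slowly or with low selectivity with an α-branched aldehyde, and the silyl ether must survive hot TsOH. The fallback does not use 3; it replaces 1, 2 and 4 by commercial 4,4-dimethylcyclohexa-2,5-dien-1-one and nitromethane and comes back at 7. Iminium catalysis with 9-amino-9-deoxy-epi-quinidine or 9-amino-9-deoxy-epi-quinine (20 mol%, pseudoenantiomer chosen for the 5S configuration of F3) and PhCO2H adds nitromethane to the dienone to give the nitromethyl enone F3. A Nef reaction (NaOMe, then TiCl3 buffered with NH4OAc) gives the aldehyde F4. NaBH(OAc)3 reduces only the aldehyde to the alcohol F5, which is silylated in the same flask (tBuPh2SiCl, imidazole) before it can add to the enone, giving 7.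

Step 8 (kinetic enol triflate next to a lactone and a tertiary α-hydrogen). Wrong-site enolisation or base damage to the spirolactone would cost material. The fallback sets out from 18 and comes back at 20, bypassing 19 and step 9. Wittig methylenation (Ph3P=CH2, THF, 0 °C) of the methyl ketone, which is far more reactive than the hindered conjugated ring A ketone, gives the isopropenyl compound F6. Allylic oxidation (SeO2 cat., tBuOOH, CH2Cl2) gives the α-substituted enal F7. Chlorite oxidation (NaClO2, NaH2PO4, 2-methylbut-2-ene, tBuOH/H2O) gives 20.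

**Further compounds**
F1 | step 7 | (5S)-5-({[tert-butyl(diphenyl)silyl]oxy}methyl)-6-(hydroxymethyl)-4,4-dimethylcyclohex-2-en-1-one (C6 epimers) | CC(C)(C)[Si](c1ccccc1)(c1ccccc1)OC[C@@H]1C(C)(C)C=CC(=O)C1CO
F2 | step 7 | {(6R)-6-({[tert-butyl(diphenyl)silyl]oxy}methyl)-5,5-dimethyl-2-[(trimethylsilyl)oxy]cyclohexa-1,3-dien-1-yl}methyl 5-{1-[(trimethylsilyl)oxy]ethenyl}cyclohex-1-ene-1-carboxylate | CC(C)(C)[Si](c1ccccc1)(c1ccccc1)OC[C@@H]1C(C)(C)C=CC(O[Si](C)(C)C)=C1COC(=O)C1=CCCC(C1)C(=C)O[Si](C)(C)C
F3 | step 2 | (5S)-4,4-dimethyl-5-(nitromethyl)cyclohex-2-en-1-one | [O-][N+](=O)C[C@@H]1C(C)(C)C=CC(=O)C1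
F4 | step 2 | (1S)-2,2-dimethyl-5-oxocyclohex-3-ene-1-carbaldehyde | O=C[C@@H]1C(C)(C)C=CC(=O)C1
F5 | step 2 | (5S)-5-(hydroxymethyl)-4,4-dimethylcyclohex-2-en-1-one | OC[C@@H]1C(C)(C)C=CC(=O)C1
F6 | step 8 | (1S,6R,4a'R,7'R,8a'S)-6-({[tert-butyl(diphenyl)silyl]oxy}methyl)-5,5-dimethyl-7'-(prop-1-en-2-yl)octahydrospiro[cyclohex-3-ene-1,4'-isochromene]-1',2-dione | C=C(C)[C@@H]1CC[C@@H]2[C@H](C1)C(=O)OC[C@]21C(=O)C=CC(C)(C)[C@H]1CO[Si](c1ccccc1)(c1ccccc1)C(C)(C)C
F7 | step 8 | 2-[(1S,6R,4a'R,7'R,8a'S)-6-({[tert-butyl(diphenyl)silyl]oxy}methyl)-5,5-dimethyl-1',2-dioxooctahydrospiro[cyclohex-3-ene-1,4'-isochromen]-7'-yl]prop-2-enal | C=C(C=O)[C@@H]1CC[C@@H]2[C@H](C1)C(=O)OC[C@]21C(=O)C=CC(C)(C)[C@H]1CO[Si](c1ccccc1)(c1ccccc1)C(C)(C)C
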